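**Retrosynthetic overview**

1. Numbering: C1 ketone, C4=C5 (Z), C6 lactone CH–O, C7=C11 butenolide alkene, C8 CH–O (methacrylate), C10 C(Me)OAc, C12 lactone C=O, C13 CH2OAc. The three esters go on last (O8 methacrylate, then O10/O13 acetates).
2. The ten-membered carbocycle is closed second, at C7–C8, by a chromium/nickel-mediated addition of a C7 alkenyl iodide to the C8 aldehyde.
3. The butenolide is made first, on the open chain: a C6 propargylic carbonate, CO and I2 are joined in one operation, forming C12–C11 and O–C6, setting C6 by chirality transfer and leaving iodide on C7.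
4. Enabling feature: in the butenolide ring (O, C12, C11, C7, C6) the carbons C6–C7–C11 lie between the lactone oxygen and the carbonyl carbon. At the propargyl level (C7≡C11, leaving group on C6) this unit takes up CO at C11 and returns the carbonyl oxygen to C6, and the fully substituted C7 keeps a replaceable iodide.
5. Chain: (S)-citramalic acid (C1, C8–C10 and the C10 stereocentre), vinyl Grignard (C2–C3), (Z)-3-iodobut-2-en-1-ol (C4–C6), a silyl propargyl ether (C7, C11, C13).

Key step: step 10

Assumption: C1 in 6, 10 and 11 is a mixture of epimers that is erased by oxidation in step 7, and the ligand antipodes in steps 8 and 12 are those that deliver the carbon nucleophile to the Re face of the aldehyde.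

**Step 1**
Reactants: 1 (S)-citramalic acid
Product: 2 [(4S)-2,2,4-trimethyl-5-oxo-1,3-dioxolan-4-yl]acetic acid
Conditions: 2,2-dimethoxypropane, TsOH (cat.), acetone, rt
Reagents that add atoms: 2,2-dimethoxypropane, COC(C)(C)OC
Why: Acetalization of the α-hydroxy acid (1,3-dioxolan-4-one formation, five-membered ring preferred over the six-membered dioxanone) masks the C1 carboxyl and the C10 hydroxyl together and leaves the C8 carboxyl free; the C10 stereocentre comes from the chiral pool and is not touched.

**Step 2**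
Reactants: 2 [(4S)-2,2,4-trimethyl-5-oxo-1,3-dioxolan-4-yl]acetic acid
Product: 3 (5S)-5-(2-hydroxyethyl)-2,2,5-trimethyl-1,3-dioxolan-4-one
Conditions: BH3·THF, THF, 0 °C to rt; then H2O
Reagents that add atoms: none
Why: Chemoselective borane reduction of the free carboxylic acid, which is reduced much faster than the dioxolanone (ester-type) carbonyl.

**Step 3**
Reactants: 3 (5S)-5-(2-hydroxyethyl)-2,2,5-trimethyl-1,3-dioxolan-4-one
Product: 4 (5S)-2,2,5-trimethyl-5-[2-(triethylsilyloxy)ethyl]-1,3-dioxolan-4-one
Conditions: Et3SiCl, imidazole, CH2Cl2, 0 °C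
Reagents that add atoms: chlorotriethylsilane, CC[Si](Cl)(CC)CC
Why: Silyl ether formation at the only hydroxyl group, done at once so that the alcohol cannot translactonize onto the dioxolanone; the triethylsilyl group is chosen because step 11 oxidizes it directly to the aldehyde.

**Step 4**
Reactants: 4 (5S)-2,2,5-trimethyl-5-[2-(triethylsilyloxy)ethyl]-1,3-dioxolan-4-one
Product: 6 (3RS,4S)-4-methyl-6-(triethylsilyloxy)hex-1-ene-3,4-diol, via aluminium lactolate 5 (not isolated)
Conditions: iBu2AlH, CH2Cl2, −78 °C; then CH2=CHMgBr, THF, −78 to 0 °C; aqueous Rochelle salt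
Reagents that add atoms: vinylmagnesium bromide, C=C[Mg]Br
Why: Partial reduction of the lactone-type carbonyl to a stable aluminium lactolate followed by Grignard addition to the α-alkoxy aldehyde that it releases on warming (acetone is lost); C1 forms as a mixture of epimers that is erased in step 7 and C10 is unchanged.

**Step 5**
Reactants: 7 but-2-yn-1-ol
Product: 9 (Z)-3-iodobut-2-en-1-ol, via cyclic alkenylalanate 8 (not isolated)
Conditions: NaAlH2(OCH2CH2OMe)2 (Red-Al), THF, 0 °C to rt; then I2, THF, −78 °C
Reagents that add atoms: iodine, II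
Why: Hydroxyl-directed trans-hydroalumination of the propargylic alcohol gives the five-membered alkenylalanate with aluminium on the methyl-bearing carbon, and iodinolysis with retention gives the Z iodide (iodine cis to CH2OH).

**Step 6**
Reactants: 6 (3RS,4S)-4-methyl-6-(triethylsilyloxy)hex-1-ene-3,4-diol; 9 (Z)-3-iodobut-2-en-1-ol
Product: 11 (2Z,6RS,7S)-3,7-dimethyl-9-(triethylsilyloxy)non-2-ene-1,6,7-triol, via alkylborane 10 (not isolated)
Conditions: 9-BBN (3.5 equiv), THF, rt; then 9, Pd(dppf)Cl2 (5 mol %), AsPh3, Cs2CO3, DMF/H2O, rt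
Reagents that add atoms: none
Why: B-alkyl Suzuki–Miyaura coupling: anti-Markovnikov hydroboration places boron on C3 and the cross-coupling of the alkenyl iodide proceeds with retention, so the Z geometry of C4=C5 in the target is taken over from 9; the excess of 9-BBN allows for the two free hydroxyl groups.

**Step 7**
Reactants: 11 (2Z,6RS,7S)-3,7-dimethyl-9-(triethylsilyloxy)non-2-ene-1,6,7-triol
Product: 12 (2Z,7S)-7-hydroxy-3,7-dimethyl-6-oxo-9-(triethylsilyloxy)non-2-enal
Conditions: IBX (3 equiv), DMSO, rt
Reagents that add atoms: none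
Why: IBX oxidation takes the primary allylic alcohol to the Z enal and the secondary alcohol of the 1,2-diol to the ketone without glycol cleavage, the tertiary alcohol and the silyl ether being inert.

**Step 8**
Reactants: 12 (2Z,7S)-7-hydroxy-3,7-dimethyl-6-oxo-9-(triethylsilyloxy)non-2-enal; 13 tert-butyldimethyl(prop-2-yn-1-yloxy)silane
Product: 14 (4S,5Z,10S)-1-(tert-butyldimethylsilyloxy)-4,10-dihydroxy-6,10-dimethyl-12-(triethylsilyloxy)dodec-5-en-2-yn-9-one
Conditions: 13 (3 equiv), ZnMe2 (3.5 equiv), (R,R)-ProPhenol (20 mol %), Ph3P=O (40 mol %), toluene, 4 °C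
Reagents that add atoms: none
Why: Zinc-ProPhenol catalysed asymmetric alkynylation: the zinc alkynylide adds to the aldehyde (not to the hindered ketone) on its Re face under ligand control, which sets C6 as S; the ligand antipode is to be confirmed by MTPA ester analysis of 14.

**Step 9**
Reactants: 14 (4S,5Z,10S)-1-(tert-butyldimethylsilyloxy)-4,10-dihydroxy-6,10-dimethyl-12-(triethylsilyloxy)dodec-5-en-2-yn-9-one
Product: 15 (4S,5Z,10S)-1-(tert-butyldimethylsilyloxy)-10-hydroxy-6,10-dimethyl-9-oxo-12-(triethylsilyloxy)dodec-5-en-2-yn-4-yl methyl carbonate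
Conditions: ClCO2Me, pyridine, DMAP (cat.), CH2Cl2, 0 °C
Reagents that add atoms: methyl chloroformate, COC(=O)Cl
Why: Carbonate formation (acylation with a chloroformate) at the secondary propargylic alcohol; the tertiary alcohol next to the ketone is too hindered to react, and a carbonate, unlike a sulfonate, is stable at this doubly activated position.

**Step 10**
Reactants: 15 (4S,5Z,10S)-1-(tert-butyldimethylsilyloxy)-10-hydroxy-6,10-dimethyl-9-oxo-12-(triethylsilyloxy)dodec-5-en-2-yn-4-yl methyl carbonate
Product: 17 (5R)-3-[(tert-butyldimethylsilyloxy)methyl]-5-[(1Z,6S)-6-hydroxy-2,6-dimethyl-5-oxo-8-(triethylsilyloxy)oct-1-en-1-yl]-4-iodofuran-2(5H)-one, via methyl allenoate 16 (not isolated)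
Conditions: Pd(PPh3)4 (5 mol %), CO (1 atm), THF/MeOH, 25 °C; then vent, I2 (3 equiv), NaHCO3, MeCN/H2O, 0 °C to rt
Reagents that add atoms: carbon monoxide, [C-]#[O+]; iodine, II; water, O
Why: Zerovalent palladium ionizes the propargylic carbonate in an anti SN2′ sense (loss of CO2 and methoxide) to a σ-allenylpalladium species with the metal on C11, CO inserts into this bond (C11–C12) and methoxide closes the cycle to give the axially chiral allenoate 16; iodine then activates the C6=C7 bond so that the ester carbonyl oxygen, the one delivered by CO, adds to C6 (O–C6) while iodine ends on C7 and the methoxy group is exchanged for oxygen from water. The closest known reaction types are the palladium-catalysed decarboxylative carbonylation of propargylic carbonates to 2,3-allenoates and the iodolactonization of 2,3-allenoates to 4-iodobutenolides, here run in one flask. The butenolide closes in a 5-endo-trig mode at the allene terminus, which is easy because the attacked π bond lies in the plane of the ester group. C6 is the only new stereocentre: centre-to-axis transfer in the anti ionization and axis-to-centre transfer in the oxy-iodination, in which the ester oxygen can only add on its own side of the allene, convert the 6S carbonate into the 6R lactone (net inversion). The step needs ionization towards the alkyne and not towards the C4=C5 alkene, which the higher reactivity of propargylic over allylic carbonates and the cis C3 substituent (1,3-strain in a π-allyl complex) should secure; it also needs iodine to choose the allene over the C4=C5 alkene, which the intramolecular oxygen nucleophile secures, while 1 atm of CO and a low palladium loading limit racemization of the allenylpalladium intermediate.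

**Step 11**
Reactants: 17 (5R)-3-[(tert-butyldimethylsilyloxy)methyl]-5-[(1Z,6S)-6-hydroxy-2,6-dimethyl-5-oxo-8-(triethylsilyloxy)oct-1-en-1-yl]-4-iodofuran-2(5H)-one
Product: 18 (3S,7Z)-8-[(2R)-4-[(tert-butyldimethylsilyloxy)methyl]-3-iodo-5-oxo-2,5-dihydrofuran-2-yl]-3-hydroxy-3,7-dimethyl-4-oxooct-7-enal
Conditions: (COCl)2, DMSO, CH2Cl2, −78 to −40 °C; then Et3N, −78 to 0 °C
Reagents that add atoms: none
Why: Swern oxidation, which converts a primary triethylsilyl ether directly into the aldehyde while the primary tert-butyldimethylsilyl ether, the tertiary alcohol and the iodobutenolide stay intact; the low temperature and short exposure to the amine guard the C6 centre.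

**Step 12**
Reactants: 18 (3S,7Z)-8-[(2R)-4-[(tert-butyldimethylsilyloxy)methyl]-3-iodo-5-oxo-2,5-dihydrofuran-2-yl]-3-hydroxy-3,7-dimethyl-4-oxooct-7-enal
Product: 19 (6R,8S,10S)-13-(tert-butyldimethylsilyloxy)-8,10-dihydroxy-1-oxogermacra-4Z,7(11)-dien-12,6-olide (ten-membered carbocycle fused at C6/C7 to the butenolide, free C8 and C10 hydroxyls)
Conditions: CrCl2 (4 equiv), NiCl2 (2 mol %), chiral 2-(4-isopropyloxazolin-2-yl)aryl methanesulfonamide ligand (4.4 equiv), Et3N, THF/MeCN, 2 mM, rt
Reagents that add atoms: none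
Why: Intramolecular Nozaki–Hiyama–Kishi reaction: nickel inserts into the activated C7–I bond, the alkenylchromium species adds to the C8 aldehyde and closes the ten-membered ring (the cis C4=C5 bond and the planar butenolide hold the ends close), ketone, lactone and free hydroxyl being tolerated; the ligand on chromium directs the attack to the Re face of the aldehyde (8S), the sense that 1,3-anti induction from the oxygenated C10 centre also favours.

**Step 13**
Reactants: 19 (6R,8S,10S)-13-(tert-butyldimethylsilyloxy)-8,10-dihydroxy-1-oxogermacra-4Z,7(11)-dien-12,6-olide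
Product: 20 (6R,8S,10S)-13-(tert-butyldimethylsilyloxy)-10-hydroxy-8-(methacryloyloxy)-1-oxogermacra-4Z,7(11)-dien-12,6-olide
Conditions: methacrylic anhydride, DMAP (cat.), pyridine, CH2Cl2, 0 °C
Reagents that add atoms: methacrylic anhydride, C=C(C)C(=O)OC(=O)C(C)=C
Why: DMAP-catalysed acylation of the secondary allylic alcohol with retention at C8; the tertiary C10 alcohol does not react under these conditions.

**Step 14**
Reactants: 20 (6R,8S,10S)-13-(tert-butyldimethylsilyloxy)-10-hydroxy-8-(methacryloyloxy)-1-oxogermacra-4Z,7(11)-dien-12,6-olide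
Product: 21 (6R,8S,10S)-10,13-dihydroxy-8-(methacryloyloxy)-1-oxogermacra-4Z,7(11)-dien-12,6-olide
Conditions: HF·pyridine, pyridine/THF, 0 °C to rt
Reagents that add atoms: none
Why: Fluoride-mediated desilylation of the primary silyl ether under buffered, non-basic conditions that leave the two esters and the lactone untouched.

**Step 15**
Reactants: 21 (6R,8S,10S)-10,13-dihydroxy-8-(methacryloyloxy)-1-oxogermacra-4Z,7(11)-dien-12,6-olide
Product: 22 CNP0115165.3, (6R,8S,10S)-10,13-diacetoxy-8-(methacryloyloxy)-1-oxogermacra-4Z,7(11)-dien-12,6-olide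
Conditions: Ac2O, Sc(OTf)3 (2 mol %), MeCN, −20 °C
Reagents that add atoms: acetic anhydride, CC(=O)OC(C)=O
Why: Lewis acid catalysed acetylation, which esterifies the primary and the hindered tertiary alcohol in one operation without an amine base that could epimerize C6 or trigger an α-ketol shift.

**Compound list**

1 | (S)-citramalic acid, (2S)-2-hydroxy-2-methylbutanedioic acid | C[C@](O)(CC(=O)O)C(=O)O | starting material
2 | [(4S)-2,2,4-trimethyl-5-oxo-1,3-dioxolan-4-yl]acetic acid | C[C@@]1(CC(=O)O)OC(C)(C)OC1=O | intermediate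
3 | (5S)-5-(2-hydroxyethyl)-2,2,5-trimethyl-1,3-dioxolan-4-one | C[C@@]1(CCO)OC(C)(C)OC1=O | intermediate
4 | (5S)-2,2,5-trimethyl-5-[2-(triethylsilyloxy)ethyl]-1,3-dioxolan-4-one | C[C@@]1(CCO[Si](CC)(CC)CC)OC(C)(C)OC1=O | intermediate
5 | diisobutylaluminium alkoxide of (5S)-2,2,5-trimethyl-5-[2-(triethylsilyloxy)ethyl]-1,3-dioxolan-4-ol (aluminium lactolate, not isolated) | C[C@@]1(CCO[Si](CC)(CC)CC)OC(C)(C)OC1O[Al](CC(C)C)CC(C)C | intermediate
6 | (3RS,4S)-4-methyl-6-(triethylsilyloxy)hex-1-ene-3,4-diol | C=CC(O)[C@@](C)(O)CCO[Si](CC)(CC)CC | intermediate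
7 | but-2-yn-1-ol | CC#CCO | starting material
8 | sodium 2,2-bis(2-methoxyethoxy)-3-methyl-2,5-dihydro-1,2-oxaaluminol-2-uide (cyclic alkenylalanate, not isolated) | CC1=CCO[Al-]1(OCCOC)OCCOC.[Na+] | intermediate
9 | (Z)-3-iodobut-2-en-1-ol | C/C(I)=C/CO | intermediate
10 | 9-[(4S)-3,4-dihydroxy-4-methyl-6-(triethylsilyloxy)hexyl]-9-borabicyclo[3.3.1]nonane (alkylborane, not isolated) | O[C@@](C)(CCO[Si](CC)(CC)CC)C(O)CCB1C2CCCC1CCC2 | intermediate
11 | (2Z,6RS,7S)-3,7-dimethyl-9-(triethylsilyloxy)non-2-ene-1,6,7-triol | OC/C=C(C)\CCC(O)[C@@](C)(O)CCO[Si](CC)(CC)CC | intermediate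
12 | (2Z,7S)-7-hydroxy-3,7-dimethyl-6-oxo-9-(triethylsilyloxy)non-2-enal | O=C/C=C(C)\CCC(=O)[C@@](C)(O)CCO[Si](CC)(CC)CC | intermediate
13 | tert-butyldimethyl(prop-2-yn-1-yloxy)silane | C#CCO[Si](C)(C)C(C)(C)C | starting material
14 | (4S,5Z,10S)-1-(tert-butyldimethylsilyloxy)-4,10-dihydroxy-6,10-dimethyl-12-(triethylsilyloxy)dodec-5-en-2-yn-9-one | CC(C)(C)[Si](C)(C)OCC#C[C@@H](O)/C=C(C)\CCC(=O)[C@@](C)(O)CCO[Si](CC)(CC)CC | intermediate
15 | (4S,5Z,10S)-1-(tert-butyldimethylsilyloxy)-10-hydroxy-6,10-dimethyl-9-oxo-12-(triethylsilyloxy)dodec-5-en-2-yn-4-yl methyl carbonate | CC(C)(C)[Si](C)(C)OCC#C[C@@H](OC(=O)OC)/C=C(C)\CCC(=O)[C@@](C)(O)CCO[Si](CC)(CC)CC | intermediate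
16 | methyl (Ra,5Z,10S)-2-[(tert-butyldimethylsilyloxy)methyl]-10-hydroxy-6,10-dimethyl-9-oxo-12-(triethylsilyloxy)dodeca-2,3,5-trienoate (not isolated) | COC(=O)C(CO[Si](C)(C)C(C)(C)C)=[C@]=C([H])/C=C(C)\CCC(=O)[C@@](C)(O)CCO[Si](CC)(CC)CC | intermediate
17 | (5R)-3-[(tert-butyldimethylsilyloxy)methyl]-5-[(1Z,6S)-6-hydroxy-2,6-dimethyl-5-oxo-8-(triethylsilyloxy)oct-1-en-1-yl]-4-iodofuran-2(5H)-one | CC(C)(C)[Si](C)(C)OCC1=C(I)[C@@H](/C=C(C)\CCC(=O)[C@@](C)(O)CCO[Si](CC)(CC)CC)OC1=O | intermediate
18 | (3S,7Z)-8-[(2R)-4-[(tert-butyldimethylsilyloxy)methyl]-3-iodo-5-oxo-2,5-dihydrofuran-2-yl]-3-hydroxy-3,7-dimethyl-4-oxooct-7-enal | CC(C)(C)[Si](C)(C)OCC1=C(I)[C@@H](/C=C(C)\CCC(=O)[C@@](C)(O)CC=O)OC1=O | intermediate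
19 | (6R,8S,10S)-13-(tert-butyldimethylsilyloxy)-8,10-dihydroxy-1-oxogermacra-4Z,7(11)-dien-12,6-olide | O[C@H]1C[C@](C)(O)C(=O)CC/C(C)=C\[C@H]2OC(=O)C(CO[Si](C)(C)C(C)(C)C)=C12 | intermediate
20 | (6R,8S,10S)-13-(tert-butyldimethylsilyloxy)-10-hydroxy-8-(methacryloyloxy)-1-oxogermacra-4Z,7(11)-dien-12,6-olide | C=C(C)C(=O)O[C@H]1C[C@](C)(O)C(=O)CC/C(C)=C\[C@H]2OC(=O)C(CO[Si](C)(C)C(C)(C)C)=C12 | intermediate
21 | (6R,8S,10S)-10,13-dihydroxy-8-(methacryloyloxy)-1-oxogermacra-4Z,7(11)-dien-12,6-olide | C=C(C)C(=O)O[C@H]1C[C@](C)(O)C(=O)CC/C(C)=C\[C@H]2OC(=O)C(CO)=C12 | intermediate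
22 | CNP0115165.3, (6R,8S,10S)-10,13-diacetoxy-8-(methacryloyloxy)-1-oxogermacra-4Z,7(11)-dien-12,6-olide | C=C(C)C(=O)O[C@H]1C[C@](C)(OC(C)=O)C(=O)CC/C(C)=C\[C@H]2OC(=O)C(COC(C)=O)=C12 | target

**Step count**

Total: 15 steps. Longest linear sequence: 14 steps (steps 1–4 and 6–15, from (S)-citramalic acid); step 5 is a one-step side branch.

**Steps most likely to fail**

Step 10. The ionization may run in part towards a π-allyl complex on the C4=C5 side, and the allene axis may erode (racemization of the allenylpalladium species, or a stepwise cationic iodocyclization through the allyl-stabilized C6 cation), which would cost regiocontrol or configuration at C6. The fallback sets out from 14 and comes back at 17. Mesylation (MsCl, Et3N, −78 °C) gives the mesylate F1, which is displaced in an anti SN2′ sense with LiCuBr2 (from CuBr·SMe2 and LiBr, THF, −78 to −20 °C) to the bromoallene F2. This fixes the allene axis under copper control before any palladium is present. Methoxycarbonylation of the allenyl bromide (Pd(PPh3)4, CO, MeOH, iPr2NEt), with oxidative addition into the C(sp2)–Br bond in retention, gives 16, now isolated, and a separate iodolactonization (I2, NaHCO3, MeCN/H2O) gives 17.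

Step 12. The alkenylchromium addition may show poor or reversed facial selectivity when the ligand and the conformation of the closing ring are mismatched, and intermolecular coupling may compete. The fallback sets out from 18 and comes back at 20. The closure is run without the chiral ligand (CrCl2, NiCl2 cat., DMSO, high dilution), and the 8R carbinol F3 is esterified under Mitsunobu conditions (methacrylic acid, PPh3, DIAD), which inverts C8 and gives 20 directly. Any 8S material is acylated as in step 13.

Step 8. Low enantioselectivity, Z to E isomerization of the enal under the zinc alkoxide conditions, or competing addition to the C1 ketone may occur. The fallback sets out from 12 and comes back at 14. The lithium acetylide of 13 (nBuLi, THF, −78 °C) is added to the aldehyde to give the C6-epimeric alcohol F4. The doubly activated carbinol is oxidized with MnO2 to the ynone F5. Noyori asymmetric transfer hydrogenation (RuCl[(S,S)-TsDPEN](p-cymene), iPrOH, rt) then reduces the ynone, much faster than the hindered C1 ketone, to 14.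

**Further compounds**

F1 | step 10 | (4S,5Z,10S)-1-(tert-butyldimethylsilyloxy)-10-hydroxy-6,10-dimethyl-9-oxo-12-(triethylsilyloxy)dodec-5-en-2-yn-4-yl methanesulfonate | CC(C)(C)[Si](C)(C)OCC#C[C@@H](OS(C)(=O)=O)/C=C(C)\CCC(=O)[C@@](C)(O)CCO[Si](CC)(CC)CC
F2 | step 10 | (3S,8Z,Ra)-11-bromo-12-(tert-butyldimethylsilyloxy)-3-hydroxy-3,7-dimethyl-1-(triethylsilyloxy)dodeca-7,9,10-trien-4-one (bromoallene) | CC(C)(C)[Si](C)(C)OCC(Br)=[C@@]=C([H])/C=C(C)\CCC(=O)[C@@](C)(O)CCO[Si](CC)(CC)CC
F3 | step 12 | (6R,8R,10S)-13-(tert-butyldimethylsilyloxy)-8,10-dihydroxy-1-oxogermacra-4Z,7(11)-dien-12,6-olide (8-epimer of 19) | O[C@@H]1C[C@](C)(O)C(=O)CC/C(C)=C\[C@H]2OC(=O)C(CO[Si](C)(C)C(C)(C)C)=C12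
F4 | step 8 | (4RS,5Z,10S)-1-(tert-butyldimethylsilyloxy)-4,10-dihydroxy-6,10-dimethyl-12-(triethylsilyloxy)dodec-5-en-2-yn-9-one | CC(C)(C)[Si](C)(C)OCC#CC(O)/C=C(C)\CCC(=O)[C@@](C)(O)CCO[Si](CC)(CC)CC
F5 | step 8 | (5Z,10S)-1-(tert-butyldimethylsilyloxy)-10-hydroxy-6,10-dimethyl-12-(triethylsilyloxy)dodec-5-en-2-yne-4,9-dione | CC(C)(C)[Si](C)(C)OCC#CC(=O)/C=C(C)\CCC(=O)[C@@](C)(O)CCO[Si](CC)(CC)CC
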